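Ring A is cut into a four-carbon vinylketene, released from a cyclobutenone, and a two-carbon ynol ether. The alternating pattern of ring A, C1 (CH2 of the ketone chain), C2 (OMe), C3 (prenyl), C4 (OH), C5 (H), C6 (OH), is what a cyclobutenone/alkoxyalkyne benzannulation delivers: one thermal operation forms C3–C4, C1–C2 and C4–C5 and closes ring A with every substituent in place, so the regiochemical problems of substituting a phloroglucinol never arise. The precursor is a 3-silyloxycyclobutenone bearing the ring B carbinol chain (TES ether, phenols as TIPS ethers) on its α-carbon, assembled from a siloxyalkyne and ketene. Silyl-only protection lets the route end with fluoride, not acid.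

Key step: step 7

Remark: ring A is numbered C1 (chain carbon) to C6 as above; ring B is the 2,4-dioxygenated phenyl ring.
Remark: ketene (14) is not a catalog chemical; it is assumed to be generated immediately before use by pyrolysis of acetone in a ketene generator and is counted as a starting material.
Remark: compounds 9 to 22 are racemic at the carbinol carbon, which becomes the ketone carbon in step 10; the target has no stereocenter.

Step 1
Reactants: 1 chloroacetaldehyde dimethyl acetal; 2 prenyl bromide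
Product: 4 1-methoxy-5-methylhex-4-en-1-yne, via sodium methoxyacetylide 3 (not isolated)
Conditions: NaNH2 (3.0 equiv), liquid NH3, −33 °C; then 2 in Et2O, −40 to −33 °C; NH4Cl quench
Reagents that add atoms: none
Why: NaNH2 eliminates methanol and then HCl from the acetal and deprotonates the methoxyacetylene formed, and the sodium alkoxyacetylide is alkylated by SN2 attack at the unhindered primary carbon of prenyl bromide (classical alkoxyacetylide alkylation in ammonia), the exact three equivalents of amide leaving no strong base to isomerize the skipped enyne.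

Step 2
Reactants: 5 2,4-dihydroxybenzaldehyde
Product: 6 2,4-bis(triisopropylsilyloxy)benzaldehyde
Conditions: TIPSCl (2.4 equiv), imidazole, DMF, rt to 40 °C
Reagents that add atoms: triisopropylsilyl chloride, CC(C)[Si](Cl)(C(C)C)C(C)C
Why: Standard silylation of both phenols; aryl TIPS ethers should tolerate organozinc, amide base, heat and periodinane oxidation and fall only to fluoride, which permits an end game without acid.

Step 3
Reactants: 6 2,4-bis(triisopropylsilyloxy)benzaldehyde; 7 propargyl bromide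
Product: 9 racemic 1-[2,4-bis(triisopropylsilyloxy)phenyl]but-3-yn-1-ol, via allenylzinc bromide 8 (not isolated)
Conditions: Zn dust, THF/sat. aq. NH4Cl, 0 °C to rt
Reagents that add atoms: none
Why: Barbier propargylation, in which the allenylzinc bromide adds to the aldehyde through a cyclic SE2' transition state to give the homopropargylic alcohol while the aqueous NH4Cl protonates the zinc alkoxide before the ortho silyl group can migrate; the new carbinol center forms as a racemate and is removed by oxidation in step 10.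

Step 4
Reactants: 9 racemic 1-[2,4-bis(triisopropylsilyloxy)phenyl]but-3-yn-1-ol
Product: 10 racemic 4-[2,4-bis(triisopropylsilyloxy)phenyl]-4-(triethylsilyloxy)but-1-yne
Conditions: TESCl, imidazole, cat. DMAP, CH2Cl2, 0 °C to rt
Reagents that add atoms: chlorotriethylsilane, CC[Si](Cl)(CC)CC
Why: Silylation of the secondary alcohol; TES is chosen because it is the one silyl ether of the molecule that buffered HF removes while the aryl TIPS ethers stay.

Step 5
Reactants: 10 racemic 4-[2,4-bis(triisopropylsilyloxy)phenyl]-4-(triethylsilyloxy)but-1-yne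
Product: 13 racemic 4-[2,4-bis(triisopropylsilyloxy)phenyl]-4-(triethylsilyloxy)-1-(triisopropylsilyloxy)but-1-yne, via lithium acetylide 11 (not isolated), via lithium ynolate 12 (not isolated)
Conditions: LiN(SiMe3)2 (2.2 equiv), anhydrous t-BuOOH (1.1 equiv), THF, −78 to 0 °C; then TIPSOTf, −78 to 0 °C
Reagents that add atoms: tert-butyl hydroperoxide, CC(C)(C)OO; triisopropylsilyl trifluoromethanesulfonate, CC(C)[Si](OS(=O)(=O)C(F)(F)F)(C(C)C)C(C)C
Why: Oxygen transfer from lithium tert-butyl peroxide to the lithium acetylide gives the lithium ynolate (Julia ynolate synthesis), which the bulky silyl triflate traps on oxygen as a stable triisopropylsilyl ynol ether; the silyloxy group sits two carbons from the anionic carbon and cannot be eliminated.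

Step 6
Reactants: 13 racemic 4-[2,4-bis(triisopropylsilyloxy)phenyl]-4-(triethylsilyloxy)-1-(triisopropylsilyloxy)but-1-yne; 14 ketene
Product: 15 racemic 2-[2-(triethylsilyloxy)-2-(2,4-bis(triisopropylsilyloxy)phenyl)ethyl]-3-(triisopropylsilyloxy)cyclobut-2-en-1-one
Conditions: ketene gas (excess) passed in, CH2Cl2, 0 °C to rt; filtration through Et3N-deactivated silica
Reagents that add atoms: none
Why: Thermal (2+2) cycloaddition of ketene to the electron-rich siloxyalkyne, whose nucleophilic chain-bearing carbon bonds to the ketene carbonyl carbon, should give the 3-silyloxy-2-alkylcyclobutenone directly as one regioisomer, so neither an enol ether hydrolysis nor a regiochemically ambiguous O-silylation of a cyclobutanedione is needed.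

Step 7
Reactants: 15 racemic 2-[2-(triethylsilyloxy)-2-(2,4-bis(triisopropylsilyloxy)phenyl)ethyl]-3-(triisopropylsilyloxy)cyclobut-2-en-1-one; 4 1-methoxy-5-methylhex-4-en-1-yne
Product: 20 racemic 3-methoxy-2-(3-methylbut-2-enyl)-4-[2-(triethylsilyloxy)-2-(2,4-bis(triisopropylsilyloxy)phenyl)ethyl]-5-(triisopropylsilyloxy)phenol, via silyloxy vinylketene 16 (not isolated), via 4-vinylcyclobutenone 17 (not isolated), via dienylketene 18 (not isolated), via cyclohexadienone 19 (not isolated)
Conditions: 4 (1.5 equiv), toluene, 80 °C then 110 °C, sealed tube, argon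
Reagents that add atoms: none
Why: Heating opens the cyclobutenone 15 by a 4π electrocyclic reaction to the silyloxy vinylketene 16, whose ketene C=C adds across ynol ether 4 in a (2+2) cycloaddition to give 4-vinylcyclobutenone 17; a second 4π opening gives dienylketene 18, which closes by 6π electrocyclization to cyclohexadienone 19 and tautomerizes to phenol 20. The closest known reaction is the Danheiser benzannulation of cyclobutenones with alkoxyalkynes, the oxygen substituent at C3 of the cyclobutenone being a substituent change inside that class that should mainly raise the temperature of the first opening, because a vinylogous ester is given up. Ring A, the only ring formed, closes in the disrotatory 6π electrocyclization that makes C4–C5, after the cycloaddition has made C3–C4 and C1–C2. No stereocenter is created: the quaternary carbon of 17 is transient and the racemic carbinol is only carried along. The one selectivity needed is the orientation of the ketene/alkyne union, and the polarization of the ynol ether secures it, since its nucleophilic prenyl-bearing carbon attacks the electrophilic ketene carbonyl carbon and the methoxy carbon therefore ends up between chain and prenyl. A methyl ynol ether has no β-hydrogen for retro-ene loss of an alkene and should survive the temperature, and the silyl ethers and the prenyl alkene are thermally inert spectators.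

Step 8
Reactants: 20 racemic 3-methoxy-2-(3-methylbut-2-enyl)-4-[2-(triethylsilyloxy)-2-(2,4-bis(triisopropylsilyloxy)phenyl)ethyl]-5-(triisopropylsilyloxy)phenol
Product: 21 racemic 1-[2-(triethylsilyloxy)-2-(2,4-bis(triisopropylsilyloxy)phenyl)ethyl]-2-methoxy-3-(3-methylbut-2-enyl)-4,6-bis(triisopropylsilyloxy)benzene
Conditions: TIPSOTf, 2,6-lutidine, CH2Cl2, 0 °C
Reagents that add atoms: triisopropylsilyl trifluoromethanesulfonate, CC(C)[Si](OS(=O)(=O)C(F)(F)F)(C(C)C)C(C)C
Why: Silylation of the only free phenol (C4–OH), so that no oxidizable phenol is present at the alcohol oxidation; the TES ether tolerates the lutidine-buffered triflate.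

Step 9
Reactants: 21 racemic 1-[2-(triethylsilyloxy)-2-(2,4-bis(triisopropylsilyloxy)phenyl)ethyl]-2-methoxy-3-(3-methylbut-2-enyl)-4,6-bis(triisopropylsilyloxy)benzene
Product: 22 racemic 1-[2,4-bis(triisopropylsilyloxy)phenyl]-2-[2-methoxy-3-(3-methylbut-2-enyl)-4,6-bis(triisopropylsilyloxy)phenyl]ethanol
Conditions: HF·pyridine, pyridine, THF, 0 °C
Reagents that add atoms: none
Why: Selective desilylation, since pyridine-buffered HF cleaves a secondary alkyl TES ether much faster than aryl TIPS ethers, and the non-ionizing medium avoids acid-promoted dehydration of the electron-rich benzylic carbinol to a stilbene.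

Step 10
Reactants: 22 racemic 1-[2,4-bis(triisopropylsilyloxy)phenyl]-2-[2-methoxy-3-(3-methylbut-2-enyl)-4,6-bis(triisopropylsilyloxy)phenyl]ethanol
Product: 23 1-[2,4-bis(triisopropylsilyloxy)phenyl]-2-[2-methoxy-3-(3-methylbut-2-enyl)-4,6-bis(triisopropylsilyloxy)phenyl]ethanone
Conditions: Dess–Martin periodinane, NaHCO3, CH2Cl2, 0 °C to rt
Reagents that add atoms: none
Why: Dess–Martin oxidation of a secondary benzylic alcohol to the aryl ketone under buffered, near-neutral conditions that should leave the aryl silyl ethers, the trisubstituted alkene and the fully protected ring A untouched; the racemic center disappears here.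

Step 11
Reactants: 23 1-[2,4-bis(triisopropylsilyloxy)phenyl]-2-[2-methoxy-3-(3-methylbut-2-enyl)-4,6-bis(triisopropylsilyloxy)phenyl]ethanone
Product: 24 glicophenone
Conditions: Bu4NF (4.4 equiv), AcOH (4.4 equiv), THF, 0 °C to rt, argon; pH 7 buffer work-up
Reagents that add atoms: none
Why: Fluoride cleavage of the four aryl TIPS ethers, buffered by acetic acid, is a global deprotection without strong acid and so avoids cyclodehydration of the C6 hydroxyl onto the ketone to a 2-arylbenzofuran and cyclization of the prenyl group onto the C4 hydroxyl.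

Compound list
1 | chloroacetaldehyde dimethyl acetal (2-chloro-1,1-dimethoxyethane) | COC(CCl)OC | starting material
2 | prenyl bromide (1-bromo-3-methylbut-2-ene) | CC(C)=CCBr | starting material
3 | sodium methoxyacetylide | COC#[C-].[Na+] | intermediate (not isolated)
4 | 1-methoxy-5-methylhex-4-en-1-yne | COC#CCC=C(C)C | intermediate
5 | 2,4-dihydroxybenzaldehyde | O=Cc1ccc(O)cc1O | starting material
6 | 2,4-bis(triisopropylsilyloxy)benzaldehyde | O=Cc1ccc(O[Si](C(C)C)(C(C)C)C(C)C)cc1O[Si](C(C)C)(C(C)C)C(C)C | intermediate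
7 | propargyl bromide (3-bromoprop-1-yne) | C#CCBr | starting material
8 | allenylzinc bromide | C=C=C[Zn]Br | intermediate (not isolated)
9 | racemic 1-[2,4-bis(triisopropylsilyloxy)phenyl]but-3-yn-1-ol | C#CCC(O)c1ccc(O[Si](C(C)C)(C(C)C)C(C)C)cc1O[Si](C(C)C)(C(C)C)C(C)C | intermediate
10 | racemic 4-[2,4-bis(triisopropylsilyloxy)phenyl]-4-(triethylsilyloxy)but-1-yne | C#CCC(O[Si](CC)(CC)CC)c1ccc(O[Si](C(C)C)(C(C)C)C(C)C)cc1O[Si](C(C)C)(C(C)C)C(C)C | intermediate
11 | lithium acetylide of 10 (racemic) | [Li]C#CCC(O[Si](CC)(CC)CC)c1ccc(O[Si](C(C)C)(C(C)C)C(C)C)cc1O[Si](C(C)C)(C(C)C)C(C)C | intermediate (not isolated)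
12 | lithium ynolate, lithium 4-[2,4-bis(triisopropylsilyloxy)phenyl]-4-(triethylsilyloxy)but-1-yn-1-olate (racemic) | [Li]OC#CCC(O[Si](CC)(CC)CC)c1ccc(O[Si](C(C)C)(C(C)C)C(C)C)cc1O[Si](C(C)C)(C(C)C)C(C)C | intermediate (not isolated)
13 | racemic 4-[2,4-bis(triisopropylsilyloxy)phenyl]-4-(triethylsilyloxy)-1-(triisopropylsilyloxy)but-1-yne | CC(C)[Si](C(C)C)(C(C)C)OC#CCC(O[Si](CC)(CC)CC)c1ccc(O[Si](C(C)C)(C(C)C)C(C)C)cc1O[Si](C(C)C)(C(C)C)C(C)C | intermediate
14 | ketene | C=C=O | starting material (gas, generated before use)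
15 | racemic 2-[2-(triethylsilyloxy)-2-(2,4-bis(triisopropylsilyloxy)phenyl)ethyl]-3-(triisopropylsilyloxy)cyclobut-2-en-1-one | O=C1CC(O[Si](C(C)C)(C(C)C)C(C)C)=C1CC(O[Si](CC)(CC)CC)c1ccc(O[Si](C(C)C)(C(C)C)C(C)C)cc1O[Si](C(C)C)(C(C)C)C(C)C | intermediate (key-step precursor)
16 | silyloxy vinylketene, racemic 2-[2-(triethylsilyloxy)-2-(2,4-bis(triisopropylsilyloxy)phenyl)ethyl]-3-(triisopropylsilyloxy)buta-1,3-dien-1-one | C=C(O[Si](C(C)C)(C(C)C)C(C)C)C(=C=O)CC(O[Si](CC)(CC)CC)c1ccc(O[Si](C(C)C)(C(C)C)C(C)C)cc1O[Si](C(C)C)(C(C)C)C(C)C | intermediate (not isolated)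
17 | 4-vinylcyclobutenone, 4-[2-(triethylsilyloxy)-2-(2,4-bis(triisopropylsilyloxy)phenyl)ethyl]-3-methoxy-2-(3-methylbut-2-enyl)-4-[1-(triisopropylsilyloxy)vinyl]cyclobut-2-en-1-one (mixture of diastereomers) | COC1=C(CC=C(C)C)C(=O)C1(CC(O[Si](CC)(CC)CC)c1ccc(O[Si](C(C)C)(C(C)C)C(C)C)cc1O[Si](C(C)C)(C(C)C)C(C)C)C(=C)O[Si](C(C)C)(C(C)C)C(C)C | intermediate (not isolated)
18 | dienylketene from ring opening of 17 (racemic, alkene geometry not defined) | C=C(O[Si](C(C)C)(C(C)C)C(C)C)C(CC(O[Si](CC)(CC)CC)c1ccc(O[Si](C(C)C)(C(C)C)C(C)C)cc1O[Si](C(C)C)(C(C)C)C(C)C)=C(OC)C(CC=C(C)C)=C=O | intermediate (not isolated)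
19 | cyclohexadienone, racemic 4-[2-(triethylsilyloxy)-2-(2,4-bis(triisopropylsilyloxy)phenyl)ethyl]-3-methoxy-2-(3-methylbut-2-enyl)-5-(triisopropylsilyloxy)cyclohexa-2,4-dien-1-one | O=C1CC(O[Si](C(C)C)(C(C)C)C(C)C)=C(CC(O[Si](CC)(CC)CC)c2ccc(O[Si](C(C)C)(C(C)C)C(C)C)cc2O[Si](C(C)C)(C(C)C)C(C)C)C(OC)=C1CC=C(C)C | intermediate (not isolated)
20 | racemic 3-methoxy-2-(3-methylbut-2-enyl)-4-[2-(triethylsilyloxy)-2-(2,4-bis(triisopropylsilyloxy)phenyl)ethyl]-5-(triisopropylsilyloxy)phenol | COc1c(CC=C(C)C)c(O)cc(O[Si](C(C)C)(C(C)C)C(C)C)c1CC(O[Si](CC)(CC)CC)c1ccc(O[Si](C(C)C)(C(C)C)C(C)C)cc1O[Si](C(C)C)(C(C)C)C(C)C | intermediate (key-step product)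
21 | racemic 1-[2-(triethylsilyloxy)-2-(2,4-bis(triisopropylsilyloxy)phenyl)ethyl]-2-methoxy-3-(3-methylbut-2-enyl)-4,6-bis(triisopropylsilyloxy)benzene | COc1c(CC=C(C)C)c(O[Si](C(C)C)(C(C)C)C(C)C)cc(O[Si](C(C)C)(C(C)C)C(C)C)c1CC(O[Si](CC)(CC)CC)c1ccc(O[Si](C(C)C)(C(C)C)C(C)C)cc1O[Si](C(C)C)(C(C)C)C(C)C | intermediate
22 | racemic 1-[2,4-bis(triisopropylsilyloxy)phenyl]-2-[2-methoxy-3-(3-methylbut-2-enyl)-4,6-bis(triisopropylsilyloxy)phenyl]ethanol | COc1c(CC=C(C)C)c(O[Si](C(C)C)(C(C)C)C(C)C)cc(O[Si](C(C)C)(C(C)C)C(C)C)c1CC(O)c1ccc(O[Si](C(C)C)(C(C)C)C(C)C)cc1O[Si](C(C)C)(C(C)C)C(C)C | intermediate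
23 | 1-[2,4-bis(triisopropylsilyloxy)phenyl]-2-[2-methoxy-3-(3-methylbut-2-enyl)-4,6-bis(triisopropylsilyloxy)phenyl]ethanone | COc1c(CC=C(C)C)c(O[Si](C(C)C)(C(C)C)C(C)C)cc(O[Si](C(C)C)(C(C)C)C(C)C)c1CC(=O)c1ccc(O[Si](C(C)C)(C(C)C)C(C)C)cc1O[Si](C(C)C)(C(C)C)C(C)C | intermediate
24 | glicophenone, 1-(2,4-dihydroxyphenyl)-2-[4,6-dihydroxy-2-methoxy-3-(3-methylbut-2-enyl)phenyl]ethanone | COc1c(CC=C(C)C)c(O)cc(O)c1CC(=O)c1ccc(O)cc1O | target

Total step count: 11. Longest linear sequence: 10 steps (5 to 24, steps 2 to 11); step 1 is the one-step side branch to 4.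

Steps most likely to fail

1. Step 7. The electrocyclic opening of the vinylogous silyl ester may be too slow. At the temperature then required, the ynol ether could polymerize, the vinylketene could dimerize before it is intercepted, and the enol silyl group could be lost. Fallback (classical construction of ring A, no annulation): it sets out from 6 and commercial 2,4,6-trihydroxybenzaldehyde and returns at 23. TIPSCl (2.1 equiv)/imidazole should leave one hydrogen-bonded ortho hydroxyl free and give 2-hydroxy-4,6-bis(triisopropylsilyloxy)benzaldehyde F1. O-Alkylation with tert-butyl 2-methylbut-3-en-2-yl carbonate and catalytic Pd(PPh3)4 in THF gives the 1,1-dimethylallyl ether, 2-(2-methylbut-3-en-2-yloxy)-4,6-bis(triisopropylsilyloxy)benzaldehyde F2. Aromatic Claisen rearrangement (toluene, 110 °C) moves the group to the only free ortho carbon and gives 2-hydroxy-3-(3-methylbut-2-enyl)-4,6-bis(triisopropylsilyloxy)benzaldehyde F3. MeI/K2CO3 in acetone gives 2-methoxy-3-(3-methylbut-2-enyl)-4,6-bis(triisopropylsilyloxy)benzaldehyde F4. In parallel, 6 is condensed with aniline and diphenyl phosphite to racemic diphenyl {anilino[2,4-bis(triisopropylsilyloxy)phenyl]methyl}phosphonate F5. Horner–Wittig reaction of the anion of F5 (KOtBu, THF, 0 °C) with F4 gives the N-phenyl enamine F6. Dilute aqueous HCl in THF at rt hydrolyses it to ketone 23, from which step 11 follows.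

2. Step 6. Ketene may oligomerize before the siloxyalkyne captures it, and the enol silyl group of the product may be lost by hydrolysis during isolation. Fallback (in-situ dichloroketene, then reductive dechlorination): it sets out from 13 and returns at 15. Dichloroacetyl chloride/Et3N in Et2O at 0 °C generates dichloroketene, which should add to 13 with the same orientation to give racemic 4,4-dichloro-2-[2-(triethylsilyloxy)-2-(2,4-bis(triisopropylsilyloxy)phenyl)ethyl]-3-(triisopropylsilyloxy)cyclobut-2-en-1-one F7. Zn dust with TMEDA/AcOH in EtOH at 0 °C then removes both chlorines and gives 15.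

3. Step 5. Oxygen transfer from the peroxide to the acetylide may be incomplete, and silylation of the ynolate on carbon would give a silylketene. Fallback (Kowalski ester homologation, no alkyne oxidation): it sets out from 6 and returns at 13. Reformatsky reaction of 6 with ethyl bromoacetate and Zn in THF gives racemic ethyl 3-[2,4-bis(triisopropylsilyloxy)phenyl]-3-hydroxypropanoate F8. TESCl/imidazole gives racemic ethyl 3-[2,4-bis(triisopropylsilyloxy)phenyl]-3-(triethylsilyloxy)propanoate F9. LiCHBr2 (from CH2Br2 and lithium 2,2,6,6-tetramethylpiperidide, THF, −78 °C) adds to the ester and, after LiN(SiMe3)2, gives the enolate of racemic 1,1-dibromo-4-[2,4-bis(triisopropylsilyloxy)phenyl]-4-(triethylsilyloxy)butan-2-one F10. n-BuLi (−78 °C to rt) triggers bromine/lithium exchange and 1,2-shift to the same lithium ynolate 12, which TIPSOTf traps as 13.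

Further compounds
F1 | step 7 | 2-hydroxy-4,6-bis(triisopropylsilyloxy)benzaldehyde | O=Cc1c(O)cc(O[Si](C(C)C)(C(C)C)C(C)C)cc1O[Si](C(C)C)(C(C)C)C(C)C
F2 | step 7 | 2-(2-methylbut-3-en-2-yloxy)-4,6-bis(triisopropylsilyloxy)benzaldehyde | C=CC(C)(C)Oc1cc(O[Si](C(C)C)(C(C)C)C(C)C)cc(O[Si](C(C)C)(C(C)C)C(C)C)c1C=O
F3 | step 7 | 2-hydroxy-3-(3-methylbut-2-enyl)-4,6-bis(triisopropylsilyloxy)benzaldehyde | CC(C)=CCc1c(O)c(C=O)c(O[Si](C(C)C)(C(C)C)C(C)C)cc1O[Si](C(C)C)(C(C)C)C(C)C
F4 | step 7 | 2-methoxy-3-(3-methylbut-2-enyl)-4,6-bis(triisopropylsilyloxy)benzaldehyde | COc1c(CC=C(C)C)c(O[Si](C(C)C)(C(C)C)C(C)C)cc(O[Si](C(C)C)(C(C)C)C(C)C)c1C=O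
F5 | step 7 | racemic diphenyl {anilino[2,4-bis(triisopropylsilyloxy)phenyl]methyl}phosphonate | O=P(Oc1ccccc1)(Oc1ccccc1)C(Nc1ccccc1)c1ccc(O[Si](C(C)C)(C(C)C)C(C)C)cc1O[Si](C(C)C)(C(C)C)C(C)C
F6 | step 7 | N-phenyl enamine, N-{1-[2,4-bis(triisopropylsilyloxy)phenyl]-2-[2-methoxy-3-(3-methylbut-2-enyl)-4,6-bis(triisopropylsilyloxy)phenyl]vinyl}aniline (alkene geometry not defined) | COc1c(CC=C(C)C)c(O[Si](C(C)C)(C(C)C)C(C)C)cc(O[Si](C(C)C)(C(C)C)C(C)C)c1C=C(Nc1ccccc1)c1ccc(O[Si](C(C)C)(C(C)C)C(C)C)cc1O[Si](C(C)C)(C(C)C)C(C)C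
F7 | step 6 | racemic 4,4-dichloro-2-[2-(triethylsilyloxy)-2-(2,4-bis(triisopropylsilyloxy)phenyl)ethyl]-3-(triisopropylsilyloxy)cyclobut-2-en-1-one | O=C1C(CC(O[Si](CC)(CC)CC)c2ccc(O[Si](C(C)C)(C(C)C)C(C)C)cc2O[Si](C(C)C)(C(C)C)C(C)C)=C(O[Si](C(C)C)(C(C)C)C(C)C)C1(Cl)Cl
F8 | step 5 | racemic ethyl 3-[2,4-bis(triisopropylsilyloxy)phenyl]-3-hydroxypropanoate | CCOC(=O)CC(O)c1ccc(O[Si](C(C)C)(C(C)C)C(C)C)cc1O[Si](C(C)C)(C(C)C)C(C)C
F9 | step 5 | racemic ethyl 3-[2,4-bis(triisopropylsilyloxy)phenyl]-3-(triethylsilyloxy)propanoate | CCOC(=O)CC(O[Si](CC)(CC)CC)c1ccc(O[Si](C(C)C)(C(C)C)C(C)C)cc1O[Si](C(C)C)(C(C)C)C(C)C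
F10 | step 5 | racemic 1,1-dibromo-4-[2,4-bis(triisopropylsilyloxy)phenyl]-4-(triethylsilyloxy)butan-2-one (formed as its lithium enolate, not isolated) | BrC(Br)C(=O)CC(O[Si](CC)(CC)CC)c1ccc(O[Si](C(C)C)(C(C)C)C(C)C)cc1O[Si](C(C)C)(C(C)C)C(C)C
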